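Oak, the flask asked about, can be kept as a ledger: the free monomer charged is the capital, and the readings are percentages of it.

- oak: free monomer 0.20 M; initiator 1.1 mM; the very flask that is asked about, followed so far
- flask: free monomer 0.20 M; initiator 1.1 mM; time 1.0 h

oak run (percent of the free monomer charged): time / min: monomer in chains / % = 2.00: 37.5; 3.00: 44.5; 4.00: 48.2; 6.00: 52.1; 8.00: 51.9; 12.0: 50.9; 20.0: 47.6

(standard deviation of a reading: 0.3 percentage points)

- when, up to 1.0 h, the flask holds most monomer in chains
- the amount of monomer in chains, in percent of the free monomer charged, at that time

- the numbers in the tables scatter by 0.3 percentage points (one standard deviation)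

The initiator is the small entry: c(initiator) lies 2.26 powers of ten below c(free monomer), and by the reading at 6.00 min each initiator charged stands against about 94.7 monomers in chains. The readings give 52.1 % at 6.00 min and 51.9 % at 8.00 min, a difference within the scatter of 0.3 percentage points, so we bracket the top between those two times, at about that height. The other 47.9 % of the charge is not in chains at 6.00 min, and the readings do not say where it stands.

Later readings show a net debit: from 12.0 min to 20.0 min oak loses 3.3 points. We carry that pace forward as the clearing time, 4.04 h, the time this loss, held steady (zero-order, in the usual term), takes to remove one whole charge. It is a reading from two scattered numbers. Our reckoning takes the 47.6 % at 20.0 min and leaves 31.1 % at 1.0 h, and the books close at 2.26 h, later than the time limit.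

The forecast gives 52.2 % at 0.12 h, inside our bracket, and says “The peak is flat, so its time is poorly fixed”.

The flask holds its most, 52.2 %, at 0.132 h.

    monomer in chains + living end → free monomer + living end, rate k1*[living end] as long as [monomer in chains] is above zero (k = 0.150 s⁻¹)
    living end + monomer in chains → dead end (k = 0.00210 M⁻¹ s⁻¹)
    free monomer + living end → monomer in chains + living end, rate k3*[living end]*[free monomer] (k = 6.40 M⁻¹ s⁻¹)
    2 free monomer → self-condensation product (k = 0.0150 M⁻¹ s⁻¹)
    free monomer + initiator → living end + monomer in chains (k = 1.20 M⁻¹ s⁻¹)
    free monomer → uncatalysed product (k = 8.50 × 10⁻⁵ s⁻¹)

That height belongs to this charge of initiator: a run with half of it reaches 37.8 %, which is 14 points under the forecast. Started from the flask's top, the clearing time of 4.04 h leaves 30.7 % at 1.0 h, and the flask holds 31.2 %. A reading of the same charge at 4.0 h falls past our reckoned close, and there the monomer in chains stands at 0 %.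

The readings stem from a simulated flask from invented constants, and the scatter is random.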